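## Retrosynthetic overview

1. The 1,2-dioxane is the second ring and is closed last. The C3–O bond comes from an intramolecular 6-exo oxa-Michael addition of the C6 hydroperoxide to a γ,γ-disubstituted butenolide. The tether forces the cis fusion, so C3 follows from C4.
2. The C6–OO bond comes from Co-catalysed Markovnikov hydroperoxysilylation (O2/Et3SiH) of a C6 exo-methylene group.
3. The butenolide is the first ring. It comes from a Z-selective HWE reaction on an α-silyloxy aldehyde, then desilylation and lactonisation. The exo-methylene group comes from a C6 ketone.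
4. The key C4–C5 bond comes from a Cu(II)–box-catalysed enantioselective Mukaiyama aldol addition of the enolsilane of 14-phenyltetradecan-2-one to methyl pyruvate. This step sets C4.
5. The ketone comes from 11-bromoundecanoic acid and PhCH2CH2MgCl (Cu-catalysed coupling), then a Weinreb ketone synthesis.

Assumption: numbering runs from C1 (lactone C=O) to C6 (peroxy carbon with CH3 and the 12-phenyldodecyl chain), and the SMILES reads (3S,4S,6S), cis-fused; because no dependable method sets an acyclic tertiary C–OO centre, C6 is made as both epimers and the (6S) compound is isolated as a diastereomer in the last step.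

## Route

Step 1
Reactants: 1 11-bromoundecanoic acid; 2 2-phenylethylmagnesium chloride (1.0 M in THF, 2.5 equiv)
Product: 4 13-phenyltridecanoic acid, via chloromagnesium 11-bromoundecanoate 3 (not isolated)
Conditions: Li2CuCl4 (3 mol %), THF, −20 °C → rt; then 1 M HCl
Reagents that add atoms: none
Why: Kochi-type Cu-catalysed sp3–sp3 Grignard cross-coupling, in which the first equivalent of 2 only makes the inert carboxylate 3 and the primary bromide then couples cleanly; no stereocentre is involved.

Step 2
Reactants: 4 13-phenyltridecanoic acid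
Product: 6 N-methoxy-N-methyl-13-phenyltridecanamide, via 13-phenyltridecanoyl imidazolide 5 (not isolated)
Conditions: CDI, CH2Cl2, rt; then MeNH(OMe)·HCl, rt
Reagents that add atoms: N,O-dimethylhydroxylamine hydrochloride, CNOC.Cl
Why: Weinreb amide formation through CDI activation, a mild and high-yielding acyl substitution on an unfunctionalised fatty acid.

Step 3
Reactants: 6 N-methoxy-N-methyl-13-phenyltridecanamide
Product: 7 14-phenyltetradecan-2-one
Conditions: MeMgBr, THF, 0 °C; then 1 M HCl
Reagents that add atoms: methylmagnesium bromide, C[Mg]Br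
Why: Weinreb ketone synthesis, in which the chelated tetrahedral adduct survives until the quench and so excludes over-addition.

Step 4
Reactants: 7 14-phenyltetradecan-2-one
Product: 9 trimethyl[(14-phenyltetradec-1-en-2-yl)oxy]silane, via lithium enolate 8 (not isolated)
Conditions: LDA, THF, −78 °C (ketone added slowly); then TMSCl, −78 °C → rt
Reagents that add atoms: chlorotrimethylsilane, C[Si](C)(C)Cl
Why: Kinetic enolisation with O-silylation, because LDA at −78 °C deprotonates a 2-alkanone at the unhindered methyl group and trapping fixes the terminal enolsilane.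

Step 5
Reactants: 9 trimethyl[(14-phenyltetradec-1-en-2-yl)oxy]silane; 10 methyl pyruvate
Product: 12 methyl (S)-2-hydroxy-2-methyl-4-oxo-16-phenylhexadecanoate, via O-trimethylsilyl aldol adduct 11 (not isolated)
Conditions: Cu(OTf)2 (10 mol %), (S,S)-t-Bu-box (11 mol %), THF, −78 °C; then 1 M HCl, rt
Reagents that add atoms: none
Why: Evans catalytic enantioselective Mukaiyama aldol addition, in which pyruvate chelates square-planar Cu(II) and the (S,S)-ligand leaves only the si face of the ketone open, so the C4–C5 bond forms with the (S) tertiary carbinol (expected 93–99 % ee, as for other enolsilanes with this catalyst).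

Step 6
Reactants: 12 methyl (S)-2-hydroxy-2-methyl-4-oxo-16-phenylhexadecanoate
Product: 13 methyl (S)-2-methyl-4-oxo-16-phenyl-2-(triethylsilyloxy)hexadecanoate
Conditions: TESOTf, 2,6-lutidine, CH2Cl2, −78 → 0 °C
Reagents that add atoms: triethylsilyl trifluoromethanesulfonate, CC[Si](CC)(CC)OS(=O)(=O)C(F)(F)F
Why: Silyl triflate protection, the standard treatment of aldol adducts, which silylates even a tertiary alcohol, blocks retro-aldol cleavage and leaves the quaternary centre untouched.

Step 7
Reactants: 13 methyl (S)-2-methyl-4-oxo-16-phenyl-2-(triethylsilyloxy)hexadecanoate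
Product: 14 methyl (S)-2-methyl-4-methylidene-16-phenyl-2-(triethylsilyloxy)hexadecanoate
Conditions: Zn, CH2Br2, TiCl4 (Lombardo reagent), THF/CH2Cl2, 0 °C → rt
Reagents that add atoms: dibromomethane, BrCBr
Why: Takai–Lombardo methylenation, whose non-basic gem-dimetallic reagent converts ketones but not esters and so avoids both E1cB loss of the β-silyloxy group and attack on the methyl ester.

Step 8
Reactants: 14 methyl (S)-2-methyl-4-methylidene-16-phenyl-2-(triethylsilyloxy)hexadecanoate
Product: 15 (S)-2-methyl-4-methylidene-16-phenyl-2-(triethylsilyloxy)hexadecan-1-ol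
Conditions: DIBAL-H (2.5 equiv), CH2Cl2, −78 → 0 °C; Rochelle salt
Reagents that add atoms: none
Why: Full ester reduction with DIBAL-H, which is more dependable than stopping at the aldehyde of a hindered ester and leaves the alkene and the TES ether inert.

Step 9
Reactants: 15 (S)-2-methyl-4-methylidene-16-phenyl-2-(triethylsilyloxy)hexadecan-1-ol
Product: 16 (S)-2-methyl-4-methylidene-16-phenyl-2-(triethylsilyloxy)hexadecanal
Conditions: DMP, CH2Cl2, rt
Reagents that add atoms: none
Why: Dess–Martin oxidation of a neopentyl-type primary alcohol under near-neutral conditions, giving an aldehyde with no α-hydrogen that therefore cannot epimerise.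

Step 10
Reactants: 16 (S)-2-methyl-4-methylidene-16-phenyl-2-(triethylsilyloxy)hexadecanal
Product: 17 methyl (S,Z)-4-methyl-6-methylidene-18-phenyl-4-(triethylsilyloxy)octadec-2-enoate
Conditions: (CF3CH2O)2P(O)CH2CO2Me, KHMDS, 18-crown-6, THF, −78 °C
Reagents that add atoms: methyl bis(2,2,2-trifluoroethyl)phosphonoacetate, COC(=O)CP(=O)(OCC(F)(F)F)OCC(F)(F)F
Why: Still–Gennari variant of the Horner–Wadsworth–Emmons reaction, in which fast irreversible elimination from the kinetic adduct gives the Z-enoate needed for ring closure.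

Step 11
Reactants: 17 methyl (S,Z)-4-methyl-6-methylidene-18-phenyl-4-(triethylsilyloxy)octadec-2-enoate
Product: 19 (S)-5-methyl-5-(2-methylidene-14-phenyltetradecyl)furan-2(5H)-one, via Z-hydroxy enoate 18 (not isolated)
Conditions: HF·pyridine, THF, 0 °C → rt
Reagents that add atoms: none
Why: Fluoride desilylation followed by spontaneous lactonisation, because the freed tertiary alcohol sits cis to the ester and closes the butenolide (gem-disubstituent effect), with the C–O bond at C4 never broken.

Step 12
Reactants: 19 (S)-5-methyl-5-(2-methylidene-14-phenyltetradecyl)furan-2(5H)-one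
Product: 20 (S)-5-methyl-5-[(S)-2-methyl-14-phenyl-2-(triethylsilylperoxy)tetradecyl]furan-2(5H)-one
Conditions: Co(thd)2 (10 mol %), O2 (1 atm), Et3SiH, ClCH2CH2Cl, rt
Reagents that add atoms: dioxygen, O=O; triethylsilane, CC[SiH](CC)CC
Why: Mukaiyama–Isayama hydroperoxysilylation, in which Co–H transfers H to the electron-rich 1,1-disubstituted alkene in preference to the hindered electron-poor butenolide and the tertiary C6 radical traps O2 without facial bias, so 20 forms about 1:1 with its C2′ epimer and the pair is carried on together.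

Step 13
Reactants: 20 (S)-5-methyl-5-[(S)-2-methyl-14-phenyl-2-(triethylsilylperoxy)tetradecyl]furan-2(5H)-one
Product: 22 plakortolide L, via hydroperoxy butenolide 21 (not isolated)
Conditions: cat. conc. HCl, MeOH, 0 °C; then Et3N (0.5 equiv), CF3CH2OH, rt; SiO2 chromatography
Reagents that add atoms: none
Why: Acid methanolysis of the silyl peroxide and then a base-catalysed intramolecular 6-exo-trig oxa-Michael addition, in which the C4 tether can deliver the peroxide only to its own face of the butenolide and so sets (3S) with cis fusion, while the (6S) bicycle is separated from its 6-epimer as a diastereomer on silica.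

## Compound list

1 | 11-bromoundecanoic acid | OC(=O)CCCCCCCCCCBr | starting material
2 | 2-phenylethylmagnesium chloride | Cl[Mg]CCc1ccccc1 | starting material
3 | chloromagnesium 11-bromoundecanoate | Cl[Mg]OC(=O)CCCCCCCCCCBr | intermediate
4 | 13-phenyltridecanoic acid | OC(=O)CCCCCCCCCCCCc1ccccc1 | intermediate
5 | 1-(1H-imidazol-1-yl)-13-phenyltridecan-1-one | O=C(CCCCCCCCCCCCc1ccccc1)n1ccnc1 | intermediate
6 | N-methoxy-N-methyl-13-phenyltridecanamide | CON(C)C(=O)CCCCCCCCCCCCc1ccccc1 | intermediate
7 | 14-phenyltetradecan-2-one | CC(=O)CCCCCCCCCCCCc1ccccc1 | intermediate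
8 | lithium 14-phenyltetradec-1-en-2-olate | [Li]OC(=C)CCCCCCCCCCCCc1ccccc1 | intermediate
9 | trimethyl[(14-phenyltetradec-1-en-2-yl)oxy]silane | C=C(O[Si](C)(C)C)CCCCCCCCCCCCc1ccccc1 | intermediate
10 | methyl pyruvate | COC(=O)C(C)=O | starting material
11 | methyl (S)-2-methyl-4-oxo-16-phenyl-2-(trimethylsilyloxy)hexadecanoate | COC(=O)[C@@](C)(O[Si](C)(C)C)CC(=O)CCCCCCCCCCCCc1ccccc1 | intermediate
12 | methyl (S)-2-hydroxy-2-methyl-4-oxo-16-phenylhexadecanoate | COC(=O)[C@@](C)(O)CC(=O)CCCCCCCCCCCCc1ccccc1 | intermediate
13 | methyl (S)-2-methyl-4-oxo-16-phenyl-2-(triethylsilyloxy)hexadecanoate | COC(=O)[C@@](C)(O[Si](CC)(CC)CC)CC(=O)CCCCCCCCCCCCc1ccccc1 | intermediate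
14 | methyl (S)-2-methyl-4-methylidene-16-phenyl-2-(triethylsilyloxy)hexadecanoate | COC(=O)[C@@](C)(O[Si](CC)(CC)CC)CC(=C)CCCCCCCCCCCCc1ccccc1 | intermediate
15 | (S)-2-methyl-4-methylidene-16-phenyl-2-(triethylsilyloxy)hexadecan-1-ol | OC[C@@](C)(O[Si](CC)(CC)CC)CC(=C)CCCCCCCCCCCCc1ccccc1 | intermediate
16 | (S)-2-methyl-4-methylidene-16-phenyl-2-(triethylsilyloxy)hexadecanal | O=C[C@@](C)(O[Si](CC)(CC)CC)CC(=C)CCCCCCCCCCCCc1ccccc1 | intermediate
17 | methyl (S,Z)-4-methyl-6-methylidene-18-phenyl-4-(triethylsilyloxy)octadec-2-enoate | COC(=O)/C=C\[C@@](C)(O[Si](CC)(CC)CC)CC(=C)CCCCCCCCCCCCc1ccccc1 | intermediate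
18 | methyl (S,Z)-4-hydroxy-4-methyl-6-methylidene-18-phenyloctadec-2-enoate | COC(=O)/C=C\[C@@](C)(O)CC(=C)CCCCCCCCCCCCc1ccccc1 | intermediate
19 | (S)-5-methyl-5-(2-methylidene-14-phenyltetradecyl)furan-2(5H)-one | O=C1C=C[C@](C)(CC(=C)CCCCCCCCCCCCc2ccccc2)O1 | intermediate
20 | (S)-5-methyl-5-[(S)-2-methyl-14-phenyl-2-(triethylsilylperoxy)tetradecyl]furan-2(5H)-one (handled as a 1:1 mixture with its C2′ epimer) | O=C1C=C[C@](C)(C[C@@](C)(OO[Si](CC)(CC)CC)CCCCCCCCCCCCc2ccccc2)O1 | intermediate
21 | (S)-5-[(S)-2-hydroperoxy-2-methyl-14-phenyltetradecyl]-5-methylfuran-2(5H)-one (handled as a 1:1 mixture with its C2′ epimer) | O=C1C=C[C@](C)(C[C@@](C)(OO)CCCCCCCCCCCCc2ccccc2)O1 | intermediate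
22 | plakortolide L, (3S,4S,6S), cis-fused 1,2-dioxane/γ-lactone | C[C@]1(CCCCCCCCCCCCc2ccccc2)C[C@]2(C)OC(=O)C[C@@H]2OO1 | target

## Step count and risks

Total step count: 13. Longest linear sequence: 13 steps (1 → 22).

**Step 5.** The risks are the regiochemical purity of 9 and the ee obtained with a long-chain ketone enolsilane. The fallback sets out from 10 and 4 and comes back at 13. S-Ethyl thioacetate (commercial) is converted with LDA and TMSCl into 1-(ethylsulfanyl)-1-(trimethylsilyloxy)ethene F1, the type of nucleophile for which this catalyst performs best. Its addition to 10 under the conditions of step 5 gives methyl (S)-4-(ethylsulfanyl)-2-hydroxy-2-methyl-4-oxobutanoate F2. Silylation with TESOTf and 2,6-lutidine gives methyl (S)-4-(ethylsulfanyl)-2-methyl-4-oxo-2-(triethylsilyloxy)butanoate F3. The chain is then attached after the aldol step. Acid 4 is degraded by decarboxylative iodination (PhI(OAc)2, I2, hν) to (12-iodododecyl)benzene F4. Zinc insertion gives (12-phenyldodecyl)zinc iodide F5. Fukuyama coupling of this reagent with the thioester (PdCl2(PPh3)2, toluene, rt) gives ketone 13.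

**Step 10.** The risk is slow or poorly Z-selective olefination of the hindered α-quaternary aldehyde. The fallback sets out from 16 and comes back at 19. HF·pyridine frees (S)-2-hydroxy-2-methyl-4-methylidene-16-phenylhexadecanal F6. Ph3P=C=C=O (Bestmann ylide, toluene, 80 °C) acylates its tertiary hydroxyl to give (S)-2-methyl-4-methylidene-1-oxo-16-phenylhexadecan-2-yl (triphenylphosphoranylidene)acetate F7. This ester ylide closes by an intramolecular Wittig reaction on the aldehyde. A five-membered ring can hold only the cis alkene, so 19 results with no E/Z issue.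

**Step 12.** The risks are competing H-atom transfer to the butenolide, over-reduction to the alcohol, and the loss of half the material because C6 is not controlled. The fallback sets out from 19 and comes back at 21, and it uses an ionic instead of a radical C–O bond formation. One equivalent of HBr (CH2Cl2, −40 °C) adds in the Markovnikov sense to the electron-rich alkene only. This gives (5S)-5-(2-bromo-2-methyl-14-phenyltetradecyl)-5-methylfuran-2(5H)-one F8 as both C2′ epimers. Silver trifluoroacetate with anhydrous ethereal H2O2 at 0 °C (silver-assisted SN1 perhydrolysis) converts the bromide into hydroperoxide 21, again together with its epimer. This material enters the Et3N/CF3CH2OH stage of step 13, and the same final separation applies.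

Further compounds
F1 | step 5 | 1-(ethylsulfanyl)-1-(trimethylsilyloxy)ethene | C=C(SCC)O[Si](C)(C)C
F2 | step 5 | methyl (S)-4-(ethylsulfanyl)-2-hydroxy-2-methyl-4-oxobutanoate | COC(=O)[C@@](C)(O)CC(=O)SCC
F3 | step 5 | methyl (S)-4-(ethylsulfanyl)-2-methyl-4-oxo-2-(triethylsilyloxy)butanoate | COC(=O)[C@@](C)(O[Si](CC)(CC)CC)CC(=O)SCC
F4 | step 5 | (12-iodododecyl)benzene | ICCCCCCCCCCCCc1ccccc1
F5 | step 5 | (12-phenyldodecyl)zinc iodide | I[Zn]CCCCCCCCCCCCc1ccccc1
F6 | step 10 | (S)-2-hydroxy-2-methyl-4-methylidene-16-phenylhexadecanal | O=C[C@@](C)(O)CC(=C)CCCCCCCCCCCCc1ccccc1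
F7 | step 10 | (S)-2-methyl-4-methylidene-1-oxo-16-phenylhexadecan-2-yl (triphenylphosphoranylidene)acetate | O=C[C@@](C)(OC(=O)C=P(c1ccccc1)(c1ccccc1)c1ccccc1)CC(=C)CCCCCCCCCCCCc1ccccc1
F8 | step 12 | (5S)-5-(2-bromo-2-methyl-14-phenyltetradecyl)-5-methylfuran-2(5H)-one | O=C1C=C[C@](C)(CC(C)(Br)CCCCCCCCCCCCc2ccccc2)O1
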